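The data come from a simulation from invented constants; noise was put on by code.

Start from amounts. The ash run holds 0.600 M of Q on 0.0120 M of Z, which is 50.0 Q for each Z, and by 6.4 min it has made 0.3076 M of G, or 25.6 G per Z charged. So each Z serves repeatedly. Write the balance of this smaller charge: the forms of Z, whatever they are, add up to what was put in, so take that charge as the divisor.

| flask | Q | Z | time |
|---|---|---|---|
| ash | 0.600 M | 0.0120 M |  |
| cedar | 0.240 M | 0.0120 M |  |
| larch | 0.600 M | 0.0180 M |  |
| alder | 0.900 M | 0.0120 M |  |
| elm | 0.200 M | 0.0120 M | 6.4 min |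

| ash run: time / min | ash run: [G] / M | cedar run: time / min | cedar run: [G] / M | larch run: time / min | larch run: [G] / M | alder run: time / min | alder run: [G] / M |
|---|---|---|---|---|---|---|---|
| 1.1 | 0.0412 | 1.1 | 0.0258 | 1.1 | 0.0644 | 1.1 | 0.0531 |
| 2.1 | 0.0884 | 2.1 | 0.0436 | 2.1 | 0.1279 | 2.1 | 0.1194 |
| 3.2 | 0.1411 | 3.2 | 0.0636 | 3.2 | 0.2014 | 3.2 | 0.1990 |
| 4.3 | 0.1998 | 4.3 | 0.0830 | 4.3 | 0.2746 | 4.3 | 0.2929 |
| 5.3 | 0.2504 | 5.3 | 0.1010 | 5.3 | 0.3328 | 5.3 | 0.3849 |
| 6.4 | 0.3076 | 6.4 | 0.1153 | 6.4 | 0.3850 | 6.4 | 0.4854 |

(readings scatter by 0.002 M)

- Overall: Q -> G, with Z as catalyst.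
- Constant volume, constant temperature.
- Bound and free are read together.
- An order is taken over about fifteen percent of the charge, up and down.

- reaction order in [Q] at the outset, round the charge of the ash run, defined at two percent of the Q turned into G (one fixed amount of G, the same in the runs compared)
- reaction order in [Z] at the outset, round the charge of the ash run, defined at two percent of the Q turned into G
- the cedar run starts with 0.360 M less of Q than the ash run, and with no G. Compared where both hold the same amount of Q, once fifteen percent of what the cedar run was charged with has turned into G, is the cedar run faster, slower or alike (within a tenth)?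
- G in the elm run at 6.4 min, as a share of the Q charged

Divide. Over its first reading the ash run gives 3.12 min⁻¹. Call this the turnover rate (turnover frequency), the G made per Z charged per minute.

The larch run gives 3.25 min⁻¹ over the same reading, close to the ash value, so I take the order in Z as 1.10. The cedar run gives 1.95 min⁻¹ and the alder run 4.02 min⁻¹, and the slope between them puts my order in Q near 0.546, a coarse figure from a wide span.

Now compare late with early. In its last interval the ash run turns over at 4.33 min⁻¹, faster than at its start, although it then holds about 0.321 M of Q. Cut that rate in proportion to Q, down to the 0.195 M of the cedar run between its first and third readings, and it is still 2.64 min⁻¹. The cedar run there shows 1.50 min⁻¹. So I commit to slower for the cedar run.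

For elm, test the cedar run against itself. Its rate per Q is 0.103 min⁻¹ at first and 0.0986 min⁻¹ at last, so the cedar rate follows Q within the scatter. Scale the mean cedar turnover rate, 1.50 min⁻¹, by the charge: elm should run at 1.25 min⁻¹, which makes 0.0961 M of G, or 48.0% of its Q.

The forecast gives 0.42 (0.3 to 0.55) in Q, below my figure, 1.05 (0.88 to 1.2) in Z, slower with the words “so cedar is slower”, and 50% (46% to 54%) for elm, above my share.

The flask gives orders of 0.47 in Q and 0.94 in Z, the cedar run slower at 0.53 of the ash rate, and 47.2% for elm, a turnover rate of 1.23 min⁻¹ against my 1.25 min⁻¹.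

    Z + Q ⇌ ZQ, settled at all times (28.20 M⁻¹)
    ZQ + Q ⇌ ZQ2, settled at all times (3.010 M⁻¹)
    ZQ2 → G + ZQ (5.106 min⁻¹)
    Q + G → 2 G (0.3234 M⁻¹ min⁻¹)
    ZQ → Zo + Q (0.1038 min⁻¹)

Where G stands at two percent of the ash charge, the larch run goes at 1.5 times the ash rate on 1.50 times the Z, so at that early point their turnover rates are alike. Up to half of the charge, the ash run's mean stands at 3.97 min⁻¹, above its first 3.12 min⁻¹, while the larch run, lower, averages 3.50 min⁻¹ over 4.76 min.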